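**Retrosynthetic overview**

1. Numbering used below (clerodane style): ring carbons C1–C10; C4 carries the carboxyl carbon C18, C5 the acetoxymethyl carbon C19, C8 the methyl C17, C9 the methyl C20 and the chain C11–C12–furan. The target is (8R,9S), C1=C10 E, C2=C3 Z, C4=C5 Z.
2. Target ⇐ hydrolysis/acetylation of the 18,19-lactone (butenolide 20) ⇐ photochemical 6π conrotatory opening of the C5–C10 bond of the cis-fused diene lactone 19. The ten-membered ring is uncovered, never closed.
3. 19 ⇐ intramolecular 2-pyrone Diels–Alder reaction with loss of CO2 from ester 17 (forms the lactone and ring A through bonds C4–C5 and C1–C10) ⇐ cyclohexenylmethanol 15 ⇐ enol triflate 14.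
4. 14 ⇐ key disconnection C9–C11: Cu-catalysed 1,4-addition of the 2-(furan-3-yl)ethyl Grignard reagent to (R)-3,4-dimethylcyclohex-2-enone 6, with triflation of the enolate. Enabling feature: C9 is 1,3 to C5 through C10, so a temporary C5–C10 bond makes ring B (C5–C6–C7–C8–C9–C10) a cyclohexenone with C5 as carbonyl, C9 as its β-carbon and the C8 methyl as the neighbouring control element.
5. Ring order: ring B (steps 1–4; the organocatalytic Michael addition sets C8) → lactone and ring A (step 10) → ten-membered ring by ring opening (step 11). The furan is bought as 3-bromofuran.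

Key step: step 7

Remark: 2-oxo-2H-pyran-3-carboxylic acid, (tributylstannyl)methanol and N-(5-chloropyridin-2-yl)triflimide are taken as catalogue reagents.

**Step 1**
Reactants: 1 propanal; 2 but-3-en-2-one (methyl vinyl ketone)
Product: 3 (R)-2-methyl-5-oxohexanal
Conditions: (S)-2-[methoxy(diphenyl)methyl]pyrrolidine (5 mol%), ethyl 3,4-dihydroxybenzoate (20 mol%), neat, 4 °C
Reagents that add atoms: none
Why: Enamine-mediated organocatalytic Michael addition of an aldehyde to an enone, in which the diphenylmethyl group of the (S)-catalyst shields one face of the E-enamine of propanal so that the future C8 stereocentre should form with R configuration.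

**Step 2**
Reactants: 3 (R)-2-methyl-5-oxohexanal
Product: 4 (R)-4-methylcyclohex-2-en-1-one
Conditions: LiOH (cat.), i-PrOH, 0 °C → rt
Reagents that add atoms: none
Why: Intramolecular aldol condensation of the methyl ketone onto the aldehyde gives the conjugated cyclohexenone, and mild base should close the ring before the α-stereocentre of the aldehyde is lost, after which that carbon is the less acidic γ-position of the enone.

**Step 3**
Reactants: 4 (R)-4-methylcyclohex-2-en-1-one
Product: 5 trimethyl{[(3S,4R)-3,4-dimethylcyclohex-1-en-1-yl]oxy}silane
Conditions: MeMgBr, CuBr·SMe2 (5 mol%), TMSCl, DMPU, THF, −78 °C; Et3N, cold aq. NaHCO3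
Reagents that add atoms: methylmagnesium bromide C[Mg]Br; chlorotrimethylsilane C[Si](C)(C)Cl
Why: Chlorosilane-accelerated Cu-catalysed conjugate addition of a Grignard reagent delivers the methyl group (future C20) and traps the enolate regiospecifically as its silyl ether; the new centre (methyl anti to the existing one) is of no consequence because it becomes sp2 in step 4.

**Step 4**
Reactants: 5 trimethyl{[(3S,4R)-3,4-dimethylcyclohex-1-en-1-yl]oxy}silane
Product: 6 (R)-3,4-dimethylcyclohex-2-en-1-one
Conditions: Pd(OAc)2 (10 mol%), O2 (1 atm), DMSO, rt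
Reagents that add atoms: none
Why: Saegusa–Ito oxidation (palladium enolate, β-hydride elimination, aerobic turnover) places the double bond exactly where the silyl enol ether was and leaves the C8 stereocentre untouched.

**Step 5**
Reactants: 7 3-bromofuran; 8 oxirane
Product: 10 2-(furan-3-yl)ethan-1-ol, via furan-3-yllithium 9 (not isolated)
Conditions: n-BuLi, THF, −78 °C; oxirane, BF3·OEt2, −78 °C; aq. NH4Cl
Reagents that add atoms: n-butyllithium [Li]CCCC (lithium ends in 9 only)
Why: Bromine–lithium exchange at −78 °C, below the temperature at which 3-lithiofuran isomerises, followed by Lewis-acid-assisted epoxide opening is a standard two-carbon homologation.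

**Step 6**
Reactants: 10 2-(furan-3-yl)ethan-1-ol
Product: 11 3-(2-bromoethyl)furan
Conditions: CBr4, PPh3, CH2Cl2, 0 °C
Reagents that add atoms: carbon tetrabromide BrC(Br)(Br)Br
Why: The Appel reaction converts the primary alcohol into the bromide under neutral conditions that the furan tolerates.

**Step 7**
Reactants: 11 3-(2-bromoethyl)furan; 6 (R)-3,4-dimethylcyclohex-2-en-1-one
Product: 14 (3S,4R)-3-[2-(furan-3-yl)ethyl]-3,4-dimethylcyclohex-1-en-1-yl trifluoromethanesulfonate, via [2-(furan-3-yl)ethyl]magnesium bromide 12 (not isolated), via bromomagnesium enolate 13 (not isolated)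
Conditions: Mg, THF, rt; 6, CuBr·SMe2 (10 mol%), THF, −40 → −20 °C; N-(5-chloropyridin-2-yl)triflimide, DMPU, −78 → 0 °C
Reagents that add atoms: magnesium [Mg] (ends in 12 and 13 only); N-(5-chloropyridin-2-yl)-1,1,1-trifluoro-N-(trifluoromethylsulfonyl)methanesulfonamide FC(F)(F)S(=O)(=O)N(c1ccc(Cl)cn1)S(=O)(=O)C(F)(F)F
Why: Magnesium inserts into the C–Br bond of 11, and Grignard reagent 12 is transmetallated to an alkylcopper(I) ate species that π-complexes enone 6, adds oxidatively at the β-carbon C9 to a copper(III) enolate and reductively eliminates to form C9–C11, leaving the regiodefined magnesium enolate 13, which the triflimide sulfonylates on oxygen. The closest known reaction type is the Cu-catalysed 1,4-addition of Grignard reagents to 3-methylcyclohex-2-enones with in-situ triflation of the enolate (three-component coupling). No ring is closed: ring B (C5–C10) is a temporary template whose C5–C10 bond is cut again in step 11. The new quaternary centre C9 is controlled by the C8 methyl group, which sits pseudoaxial to avoid A(1,2) strain with the C9 methyl, so that stereoelectronically favoured axial attack comes from the opposite face and places C11 trans to C17 (9S). The step needs 1,4- over 1,2-addition, secured by catalytic copper at low temperature, and an unscrambled enolate, secured by trapping 13 as the C5=C10 triflate before any proton source is present; in one operation it joins the two halves, sets C9 and turns the ketone that made C9 electrophilic into the handle for C19.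

**Step 8**
Reactants: 14 (3S,4R)-3-[2-(furan-3-yl)ethyl]-3,4-dimethylcyclohex-1-en-1-yl trifluoromethanesulfonate
Product: 15 {(3S,4R)-3-[2-(furan-3-yl)ethyl]-3,4-dimethylcyclohex-1-en-1-yl}methanol
Conditions: Bu3SnCH2OH, Pd(PPh3)4 (5 mol%), LiCl, 1,4-dioxane, 90 °C
Reagents that add atoms: (tributylstannyl)methanol CCCC[Sn](CCCC)(CCCC)CO
Why: Stille coupling of the enol triflate with the hydroxymethylstannane (chloride-assisted oxidative addition, transmetallation, reductive elimination) replaces the triflate by C19 as a free CH2OH.

**Step 9**
Reactants: 15 {(3S,4R)-3-[2-(furan-3-yl)ethyl]-3,4-dimethylcyclohex-1-en-1-yl}methanol; 16 2-oxo-2H-pyran-3-carboxylic acid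
Product: 17 {(3S,4R)-3-[2-(furan-3-yl)ethyl]-3,4-dimethylcyclohex-1-en-1-yl}methyl 2-oxo-2H-pyran-3-carboxylate
Conditions: EDC·HCl, DMAP (5 mol%), CH2Cl2, 0 °C → rt
Reagents that add atoms: none
Why: Steglich-type carbodiimide esterification of a primary allylic alcohol, run cold with little DMAP because the pyrone is itself an acceptor, installs the diene on the C19 oxygen through the future C18 carbonyl.

**Step 10**
Reactants: 17 {(3S,4R)-3-[2-(furan-3-yl)ethyl]-3,4-dimethylcyclohex-1-en-1-yl}methyl 2-oxo-2H-pyran-3-carboxylate
Product: 19 cis-fused diene lactone (ring A = cyclohexa-1,3-diene C1=C2–C3=C4; γ-lactone C18–O–C19 on C4/C5; H-10 cis to C19), via bridged lactone adduct 18 (not isolated)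
Conditions: 1,2-dichlorobenzene (0.01 M), BHT (cat.), Ar, sealed tube, 180 °C
Reagents that add atoms: none
Why: Intramolecular inverse-electron-demand Diels–Alder reaction of the 2-pyrone with the tethered ring alkene C5=C10, followed by retro-Diels–Alder loss of CO2 from 18, gives the cyclohexadiene; suprafacial addition to the ring alkene makes C19 and H-10 cis (cis ring fusion), the face anti to the pseudoaxial C9 methyl (shown) should prevail, and the other cis-fused isomer would converge to the same product in step 11.

**Step 11**
Reactants: 19 cis-fused diene lactone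
Product: 20 seco butenolide (18,19-lactone of the ten-membered triene; C2=C3 Z; C1=C10 E)
Conditions: hν (300 nm), degassed Et2O, −20 °C, run to partial conversion with recycling of 19
Reagents that add atoms: none
Why: Photochemical 6π conrotatory electrocyclic ring opening of a cyclohexa-1,3-diene (the provitamin D type of reaction) cuts C5–C10; because C18 and C19 stay tied in the five-membered lactone, C19 must turn outward, conrotation then turns C9 outward and H-10 inward so that C1=C10 can only form E, and the new C2=C3 bond is Z because it was part of ring A.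

**Step 12**
Reactants: 20 seco butenolide
Product: 22 target acid (19-acetate of the 5,10-seco acid; 8R,9S), via potassium hydroxy carboxylate 21 (not isolated)
Conditions: KOH (1.05 equiv), THF/H2O, 0 °C; evaporate, PhMe azeotrope; Ac2O, pyridine, DMAP (cat.), 0 °C; H2O, then 1 M HCl to pH 4, 0 °C
Reagents that add atoms: potassium hydroxide [K+].[OH-]; acetic anhydride CC(=O)OC(C)=O
Why: Saponification opens the butenolide to the (Z)-hydroxy carboxylate, whose primary allylic hydroxyl is acetylated under DMAP catalysis while the acid stays masked as its salt (any mixed anhydride is hydrolysed on work-up), and material that closes back is 20 again and can be recycled.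

**Compound list**

1 | propanal | CCC=O | starting material
2 | but-3-en-2-one (methyl vinyl ketone) | CC(=O)C=C | starting material
3 | (R)-2-methyl-5-oxohexanal | O=C[C@H](C)CCC(C)=O | intermediate
4 | (R)-4-methylcyclohex-2-en-1-one | O=C1C=C[C@H](C)CC1 | intermediate
5 | trimethyl{[(3S,4R)-3,4-dimethylcyclohex-1-en-1-yl]oxy}silane | C[Si](C)(C)OC1=C[C@@H](C)[C@H](C)CC1 | intermediate
6 | (R)-3,4-dimethylcyclohex-2-en-1-one | O=C1C=C(C)[C@H](C)CC1 | intermediate
7 | 3-bromofuran | Brc1ccoc1 | starting material
8 | oxirane | C1CO1 | starting material
9 | furan-3-yllithium | [Li]c1ccoc1 | intermediate (not isolated)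
10 | 2-(furan-3-yl)ethan-1-ol | OCCc1ccoc1 | intermediate
11 | 3-(2-bromoethyl)furan | BrCCc1ccoc1 | intermediate
12 | [2-(furan-3-yl)ethyl]magnesium bromide | Br[Mg]CCc1ccoc1 | intermediate (not isolated)
13 | bromomagnesium (3S,4R)-3-[2-(furan-3-yl)ethyl]-3,4-dimethylcyclohex-1-en-1-olate | Br[Mg]OC1=C[C@@](C)(CCc2ccoc2)[C@H](C)CC1 | intermediate (not isolated)
14 | (3S,4R)-3-[2-(furan-3-yl)ethyl]-3,4-dimethylcyclohex-1-en-1-yl trifluoromethanesulfonate | O=S(=O)(OC1=C[C@@](C)(CCc2ccoc2)[C@H](C)CC1)C(F)(F)F | intermediate
15 | {(3S,4R)-3-[2-(furan-3-yl)ethyl]-3,4-dimethylcyclohex-1-en-1-yl}methanol | OCC1=C[C@@](C)(CCc2ccoc2)[C@H](C)CC1 | intermediate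
16 | 2-oxo-2H-pyran-3-carboxylic acid | OC(=O)C1=CC=COC1=O | starting material
17 | {(3S,4R)-3-[2-(furan-3-yl)ethyl]-3,4-dimethylcyclohex-1-en-1-yl}methyl 2-oxo-2H-pyran-3-carboxylate | O=C(OCC1=C[C@@](C)(CCc2ccoc2)[C@H](C)CC1)C1=CC=COC1=O | intermediate
18 | bridged lactone adduct: 2-oxabicyclo[2.2.2]oct-5-en-3-one core with the O–C(=O) bridge from C1 to C4, the γ-lactone C18–O–C19 on C4/C5 and ring B on C5/C10 (drawn with ring B syn to the O–C(=O) bridge; either orientation loses CO2 to 19) | O=C1OC[C@@]23CC[C@@H](C)[C@](C)(CCc4ccoc4)[C@@H]2[C@H]2C=C[C@@]13C(=O)O2 | intermediate (not isolated)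
19 | cis-fused diene lactone: ring A cyclohexa-1,3-diene (C1=C2–C3=C4), C4 bears the lactone carbonyl C18, quaternary C5 bears the lactone CH2 (C19), H-10 cis to C19 and to both methyl groups, C8/C9 as in 14 | O=C1OC[C@@]23CC[C@@H](C)[C@](C)(CCc4ccoc4)[C@@H]2C=CC=C13 | intermediate
20 | seco butenolide: 18,19-lactone of the ten-membered triene, C4=C5 inside the butenolide, C2=C3 Z, C1=C10 E, (8R,9S) | O=C1OCC2=C1/C=C\C=C\[C@@](C)(CCc3ccoc3)[C@H](C)CC2 | intermediate
21 | potassium salt of the (Z)-hydroxy acid from 20 (19-hydroxy-18-carboxylate) | OC/C1=C(C(=O)[O-])/C=C\C=C\[C@@](C)(CCc2ccoc2)[C@H](C)CC1.[K+] | intermediate (not isolated)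
22 | (1(10)Z,2Z,4E,6S,7R)-10-(acetoxymethyl)-6-[2-(furan-3-yl)ethyl]-6,7-dimethylcyclodeca-1(10),2,4-triene-1-carboxylic acid | CC(=O)OC/C1=C(C(=O)O)/C=C\C=C\[C@@](C)(CCc2ccoc2)[C@H](C)CC1 | target

**Step count and risks**

Total step count: 12. Longest linear sequence: 10 steps (steps 1–4 and 7–12).

Steps most likely to fail:

- **Step 10 (pyrone Diels–Alder/CO2 loss).** The ester link between pyrone and ring B rests in its s-trans form, which holds diene and alkene apart. At the temperature needed for the intramolecular cycloaddition, the pyrone may therefore be consumed by intermolecular cycloaddition (also with the furan) or by decomposition. Fallback, setting out from 15 and returning at 19: 15 is esterified with propiolic acid (DCC, CH2Cl2, −20 °C) to the propiolate ester F1. F1 is then treated with acetylene (1 atm) and a cationic Rh(I)/BINAP catalyst (1,2-dichloroethane, 60 °C). This [2+2+2] cycloaddition of a 1,6-enyne with an external alkyne closes lactone and ring A on the metal (oxidative cyclisation forming C4–C5, acetylene insertion, reductive elimination forming C1–C10). It again adds syn across C5=C10 and gives 19 without any CO2 extrusion.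

- **Step 11 (photochemical ring opening).** Butenolide 20 absorbs in the same window as 19 and may be drained by photochemical re-closure, E/Z scrambling at C1=C10 or further rearrangement, so that it does not build up. Fallback, from 19 to 22, exchanges the order of the last two events. 19 is saponified (KOH, THF/H2O, 0 °C) to the potassium salt of the bicyclic hydroxy acid F2 and acetylated (Ac2O, pyridine, DMAP; then pH 4) to the bicyclic acetoxy dienoic acid F3; material that lactonises again is simply 19. F3 is then irradiated (300 nm, degassed Et2O, −20 °C). Its ring-opened product is 22 itself, a twisted cross-conjugated triene acid expected to absorb at shorter wavelength than the planar dienoic acid F3. The sense of conrotation is then set by H-10 turning inward in preference to the quaternary C9.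

- **Step 12 (lactone opening/acetylation).** The ring-opened state may be lost: the anhydride activates the carboxylate and the free hydroxyl closes back to the butenolide faster than it is acetylated. Fallback, from 21 (made from 20 as in step 12) to 22, takes the carboxylate out of play before any acylating agent is present. 21 is alkylated with allyl bromide (DMF, 0 °C) to the hydroxy allyl ester F4, which is acetylated at once (Ac2O, pyridine, DMAP, 0 °C) to the acetoxy allyl ester F5. The allyl ester is then removed with Pd(PPh3)4 (2 mol%) and morpholine (THF, 0 °C), conditions under which the hindered allylic acetate on the tetrasubstituted, ester-conjugated double bond should not ionise.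

**Further compounds**

F1 | step 10 | {(3S,4R)-3-[2-(furan-3-yl)ethyl]-3,4-dimethylcyclohex-1-en-1-yl}methyl prop-2-ynoate | C#CC(=O)OCC1=C[C@@](C)(CCc2ccoc2)[C@H](C)CC1
F2 | step 11 | potassium salt of the bicyclic hydroxy acid (lactone of 19 opened; 19-hydroxy-18-carboxylate, cis-fused diene) | OC[C@@]12CC[C@@H](C)[C@](C)(CCc3ccoc3)[C@@H]1C=CC=C2C(=O)[O-].[K+]
F3 | step 11 | bicyclic acetoxy dienoic acid (19-acetate of the opened form of 19) | CC(=O)OC[C@@]12CC[C@@H](C)[C@](C)(CCc3ccoc3)[C@@H]1C=CC=C2C(=O)O
F4 | step 12 | allyl ester of the (Z)-hydroxy acid from 20 | OC/C1=C(C(=O)OCC=C)/C=C\C=C\[C@@](C)(CCc2ccoc2)[C@H](C)CC1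
F5 | step 12 | allyl ester of target acid 22 | CC(=O)OC/C1=C(C(=O)OCC=C)/C=C\C=C\[C@@](C)(CCc2ccoc2)[C@H](C)CC1
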